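The runs stem from a simulated flask from invented constants; scatter was added.

Amounts come first: these flasks take their substrate in equal portions, and every percentage counts the whole charge, also what has not yet gone in.

| setting | Friday's | Saturday's | Tuesday's | autumn | winter | midnight | spring |
|---|---|---|---|---|---|---|---|
| substrate | 0.50 M (in portions, 4) | 0.50 M (in portions, 4) | 0.33 M (in portions, 4) | 0.50 M (in portions, 4) | 0.30 M (in portions, 4) | 0.50 M (in portions, 4) | 0.30 M (in portions, 4) |
| reagent | 0.65 M | 0.65 M | 0.65 M | 0.650 M | 0.650 M | 0.650 M | 0.650 M |
| transfer agent | 0.018 M | 0.055 M | 0.050 M | 0.0500 M | 0.0500 M | 0.0150 M | 0.0150 M |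
| initiator | 26 mM | 26 mM | 26 mM | 26 mM | 26 mM | 26 mM | 26 mM |
| remark | run made earlier; portions every 20 h | run made earlier; portions every 20 h | run made earlier; portions every 20 h | the portions of substrate follow each other after 20 h, the first at the start | the portions of substrate follow each other after 20 h, the first at the start | the portions of substrate follow each other after 20 h, the first at the start | the portions of substrate follow each other after 30 h, the first at the start |
| time |  |  |  | 3.0 d | 3.0 d | 3.0 d | 3.0 d |

| run | time / h | target / % | substrate / % |
|---|---|---|---|
| Friday's | 8.00 | 3.0 | 21.3 |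
| Friday's | 15.0 | 5.4 | 18.5 |
| Friday's | 20.0 | 7.3 | 16.0 |
| Friday's | 30.0 | 12.4 | 35.1 |
| Friday's | 40.0 | 18.0 | 27.9 |
| Saturday's | 8.00 | 0.6 | 23.7 |
| Saturday's | 15.0 | 1.6 | 22.1 |
| Saturday's | 20.0 | 2.5 | 21.4 |
| Saturday's | 30.0 | 3.0 | 44.3 |
| Saturday's | 40.0 | 4.0 | 41.9 |
| Tuesday's | 3.00 | 0.5 | 23.9 |
| Tuesday's | 10.0 | 2.1 | 21.9 |
| Tuesday's | 15.0 | 2.5 | 20.1 |
| Tuesday's | 25.0 | 4.3 | 42.2 |
| Tuesday's | 40.0 | 6.1 | 37.9 |

(each reading ± 0.3 percentage points)

- percentages count the whole charge, also what has not yet gone in

1. the flasks by amount of target, in percent of the substrate charged, highest first, at 3.0 d (autumn / winter / midnight / spring)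
2. the same order at 12 d (autumn / winter / midnight / spring)
3. the amount of target, in percent of the substrate charged of the flask you put first, at 3.0 d
4. the amount of target, in percent of the substrate charged of the flask you put last, at 3.0 d

Two chemists read these runs differently. The first compares target per hour up to the second portion. Friday makes 1.82 mM h⁻¹ at 0.018 M of transfer agent and Saturday 0.625 mM h⁻¹ at 0.055 M, a ratio of 2.91 against 3.06 in [transfer agent]. So this chemist takes the rate to go as one over [transfer agent], rising slowly, and carries it forward. That is the forecast: spring > midnight > winter > autumn at 3.0 d, with 48% (range 40% to 56%) for spring, 42% for midnight and 7.6% for autumn. On spring it says: “Spring runs faster than its feed and is feed-starved”. At 12 d it gives midnight > spring > winter > autumn.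

The second chemist counts what is missing. At the last reading, substrate and target fall short of the two portions then in, which gives a mean loss of 0.513 mM h⁻¹ on Friday, 0.513 mM h⁻¹ on Saturday and 0.495 mM h⁻¹ on Tuesday, though [transfer agent] and substrate differ; the initiator is the same in these runs. This chemist supposes that each bit lost takes one transfer agent with it, and replaces the curve by that mean. The clearing time, starting [transfer agent] divided by the mean loss, is the usual induction period. For midnight and spring it is 29.3 h, for autumn and winter 97.6 h, so 3.0 d lies beyond the first pair and short of the second.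

By this reckoning Friday clears at 35.1 h, and between its last readings it makes 2.80 mM h⁻¹, while Saturday, far from clearing, makes 0.500 mM h⁻¹. Spring's last portion comes at 90.0 h, after 3.0 d, so by then spring has 75.0% of its substrate in, while midnight, whose last portion comes at 60.0 h, has its whole charge in. This chemist puts midnight first, above the forecast's figure, but gives no number, since no run goes far past clearing.

The flask gives midnight > spring > winter > autumn at 3.0 d: midnight 67.7%, spring 50.6%, winter 11.5%, autumn 6.40%. At 12 d it gives spring > midnight > winter > autumn. The first chemist's view keeps the flasks whose clearing time lies beyond the reading: autumn came to 6.40% against the forecast's 7.6%.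

    initiator → 2 initiating radical (k = 2.50 × 10⁻⁶ s⁻¹)
    substrate + initiating radical → capped initiator + first chain carrier (k = 4500 L mol⁻¹ s⁻¹)
    reagent + first chain carrier → target + second chain carrier (k = 630 L mol⁻¹ s⁻¹)
    substrate + second chain carrier → released group + first chain carrier (k = 380 L mol⁻¹ s⁻¹)
    transfer agent + first chain carrier → side product A + idle radical (kL = 6000 L mol⁻¹ s⁻¹)
    2 idle radical → ended radicals (k = 2.10 × 10⁸ L mol⁻¹ s⁻¹)
    2 first chain carrier → ended chains A (k = 4.00 × 10⁷ L mol⁻¹ s⁻¹)
    2 second chain carrier → ended chains B (k = 2.00 × 10⁷ L mol⁻¹ s⁻¹)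
    crystals ⇌ released group, rate k9*(cs9 - [released group]) while solid is left; crystals form when [released group] > cs9 (solubility = 0.0610 M, k = 0.00120 s⁻¹)
    substrate + target → side product B (k = 4.20 × 10⁻⁶ L mol⁻¹ s⁻¹)
    reagent ⇌ dormant form (K = 1.70, k = 1.40 × 10⁻⁶ s⁻¹)

Midnight's clearing time of 29.3 h lies inside 3.0 d, and at 3.00 d its transfer agent stands at 0% of the charge. Autumn's clearing time of 97.6 h lies beyond 3.0 d, and the passing of transfer agent and first chain carrier into side product A and idle radical is the main reason for autumn's low target: with that step taken away, autumn gives 75.4% instead of 6.40%. The reckoning runs short: autumn still holds 51% where it leaves 26.2%. A neighbour of midnight charged with 0.060 M of transfer agent has a clearing time of 117 h, beyond 3.0 d, and holds 5.01% of target.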